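## Structural features

The target is the diester of a centrosymmetric cyclobutane-1,3-dicarboxylic acid with two identical amino alcohols. The diacid is the head-to-tail dimer of 4-hydroxycinnamic acid, with each carboxyl cis to one neighbouring aryl group and trans to the other. Each amino alcohol is a cis-fused bicycle: an N-methylpiperidine (C1, N2, C3, C4, C4a, C7a) sharing the C4a–C7a bond with a cyclopentane (C4a, C5, C6, C7, C7a), configuration (4R,4aS,6R,7S,7aR). Its five stereocentres are contiguous (C4, C4a, C7a, C7, C6). On the cyclopentane the C6 oxygen and the C7 methyl are cis and share a face with the two ring-fusion hydrogens; C1 and C4 leave from the opposite face, and the C4 methyl is cis to C5. Fragile points are the cyclobutane centres alpha to the esters (epimerization through enolate or ketene, cycloreversion under UV), the free phenols, the two tertiary amines and the hindered secondary esters. Because the diacid is achiral, two identical enantiopure alcohols can give only one diester, so the real difficulty lies in the amino alcohol: a cis O/CH3 pair at C6/C7 beside a trans C7/C7a and a cis C7a/C4a relationship, none of which simple equilibration on a cyclopentane would give. The key step uses the cis C6–O/C7–CH3 pair: the methyl carbon is delivered from O6 through a temporary five-membered ring (O6, Si, CH2, C7, C6) that the target does not contain, and the C7a radical left behind closes the cyclopentane onto C4a.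

## Logic of the disconnections

26 to 25: the two phenolic O–H bonds are masked as silyl ethers. This lets the diacid be activated as an acid chloride; the forward step must free the phenols without touching the esters or the centres alpha to them.

25 to 19 (twice) and 23, through 24: the two acyl–oxygen bonds are cut. 23 is achiral and centrosymmetric and both alcohols are the same, so the cut halves the problem without any selectivity issue. The forward step must acylate a hindered secondary alcohol with retention at C6 and without epimerizing the cyclobutane.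

23 to 21 to 20 (twice): the two cyclobutane C–C bonds are cut along the head-to-tail [2+2] axis, back to two molecules of one achiral alkene. All four ring centres come from crystal packing; the forward step needs the photoreactive crystal form.

19 to 18: the C4–H bond is removed to leave an exocyclic alkene. This takes away one stereocentre; the forward hydrogenation must add hydrogen to C4 from the face anti to C5.

18 to 16, through 17: the N2–C3 bond is cut. The piperidine becomes an amine and an allylic chloride on one cyclopentane; the forward step is a 6-exo N-alkylation that must beat intermolecular alkylation.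

16 to 15: the C3–Cl bond is cut back to an isopropenyl group, the form in which the radical fragmentation leaves C4. The forward step must functionalize the methyl group and not the C4a–H.

15 to 14: the C7 methyl and the C6 hydroxyl are reconnected through silicon. This identifies the methyl carbon as a tethered CH2; the forward step must cleave one C–Si and one Si–O bond without base-induced alkene migration.

14 to 13 (key): the CH2–C7 and C7a–C4a bonds are cut. Two rings and three stereocentres are removed and an acyclic diene with one stereocentre remains. The forward step must close both rings in sequence, in the closure mode that puts the C5 chain and C7a cis on the first ring.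

13 to 11 and 12: the O–Si bond is cut; the demand is only a mild silylation of a secondary allylic alcohol.

11 to 6 and 8, through 9 and 10: the C6–C7 bond is cut between an aldehyde carbon and an (E)-alkenyl metal. The two halves are achiral, and the forward step must set C6 by catalyst control on an alpha-unbranched aldehyde.

8 to 7 and 6 to 5, 4, 3, 2, 1: protecting-group and oxidation-level changes. The allylic C–S bond is traced to an allylic C–H bond of a prenyl-type alkene and the aldehyde to a primary alcohol; the forward steps must keep the beta,gamma-alkene out of conjugation.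

## Other disconnections considered

Alternative 1: The cut is C1–C7a, with N2, C1 and the N-methyl group bought in as sarcosine, A1. Keto acid A2, in which A1 is N-acylated by an acetyl group that carries a 3-oxocyclopentyl ring on its alpha-carbon, would be electrolysed under Hofer–Moest (non-Kolbe) conditions in methanol. The carboxyl carbon is lost, C1 becomes an N-acyliminium carbon after Lewis-acid ionization of the N,O-acetal, and the enol of the C7 ketone attacks through C7a to give keto lactam A3.
- In its favour: C1 is activated without a reagent, no tin is used, and a six-membered closure onto a cyclopentanone can only be cis. The N-methyl lactam ring is finished in one step; on this point it is better than the chosen plan, which needs steps 10 to 13 for the piperidine.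
- Against it here: A3 carries none of the three substituents that make the target hard. The C7 methyl and C6 hydroxyl would have to be built from a C7 ketone with a carbonyl transposition, and a cis O/CH3 pair trans to C1 is not what alkylation followed by reduction or hydroboration naturally gives. The C4 methyl would be introduced alpha to the lactam, where alkylation from the convex face gives the wrong epimer and a further kinetic protonation is needed. Enolization of the ketone towards C6 would divert the Mannich step.
- Comparison: A3 is a simpler core but further from the target (two of the five stereocentres, against four in 14). Mechanistically it is a well-behaved polar closure, whereas the radical cascade has an intrinsic facial problem at C7. In step count the early gain would probably be spent on late redox and alkylation steps.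

Alternative 2: The cuts are C4a–C7a, C3–C4 and N2–C1. Diyne A4, whose tether already holds C5, the silylated C6 carbinol and the C7 methyl, would be combined with isocyanate A5 (methyl isocyanate) on zerovalent nickel, for example Ni(cod)2 with an N-heterocyclic carbene ligand, to give pyridone A6. Hydrogenation of the pyridone ring and reduction of the lactam would follow. A6 must carry the (6R,7S) configuration shown in the block below; the (6S,7R) form would lead to the enantiomeric series.
- In its favour: both rings, the N-methyl group and the C4 methyl come in one convergent step. The C6/C7 pair would be set in A4 by an anti-selective allenylmetal addition to an aldehyde, a dependable reaction, whereas the chosen cascade relies on the less favoured rotamer of a radical closure; on this point the alternative is the better.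
- Against it here: (a) only hydrogen versus methyl distinguishes the two alkyne termini of A4 that must choose between the carbonyl carbon and the nitrogen of A5; (b) A5 is volatile and highly toxic; (c) decisively, the all-cis hydrogenation of A6 would have to deliver three hydrogens (C4, C4a, C7a) on the face that already carries the silyl ether and the methyl group. Addition from the open face would place C1 and C4 cis to O6 and the C7 methyl, a diastereomer of the target, and pyridones are reluctant hydrogenation substrates.
- Comparison: at best equal in step count to the bicycle and superior in convergence, but it puts three centres at risk at once. The cascade, when the first closure goes the right way, sets C7a and C4a from the convex face in the sense the target needs.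

Alternative 3: The cuts are C6–C7 and C7a–C4a. Nitro enoate A7 and enal A8 (but-2-enal) would be joined by a secondary-amine catalyst of the diarylprolinol silyl ether type. The nitronate carbon C6 of A7 adds to the iminium ion of A8 at C7, and the resulting enamine then adds through C7a to C4a of the tethered enoate, giving cyclopentane A9.
- In its favour: one catalytic, metal-free step from the two achiral components A7 and A8 delivers every carbon of the amino alcohol except the N-methyl group. The nitro group is a latent C6 oxygen (Nef reaction), and the aldehyde and ester are ready for reductive amination and lactam formation. In step economy and in avoiding tin it is better than the chosen plan.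
- Against it here: A9 has the trans,trans arrangement, so of its defined centres only C4a is as the target needs it. C7a must be inverted when the cis-fused lactam closes, and C7 must then be inverted through enolization of the derived C6 ketone. C6 depends on a late hydride reduction and C4 on equilibration alpha to the lactam carbonyl, whose preferred sense is not obvious. The alpha-methyl enoate of A7 is also a sluggish acceptor for an enamine.
- Comparison: shorter and cleaner on paper, and equal in relaying everything from one catalyst-set centre. But it is a chain of thermodynamic corrections, whereas the chosen plan fixes C7a and C4a kinetically in the key step and C6 before it.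

Key step: step 9

Notes on the design of 13, and one assumption.
- The silicon tether by itself guarantees only that the new C7–CH2 bond is syn to the C6 oxygen. The configuration of C7 relative to the C5 chain is decided by the rotamer about C6–C7 in the first closure, and only the closure that puts the C5 chain and C7a on the same side of the oxasilolane can go on to the cyclopentane. This mode is the one the usual chair model for 4-substituted hexenyl radicals disfavours, so it is the main weakness of the plan.
- For that reason 13 keeps the (E)-alkene at C7=C7a (a (Z)-alkene would force the C6 hydrogen into the alkene plane and with it the unproductive mode), keeps the small dimethylsilyl group, and is cyclized hot.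
- Phenylthiyl does not abstract bromine; the stannane reduces it to thiophenol, a faster hydrogen donor than the stannane itself, so dilution matters.
- The siloxane is cleaved with fluoride directly after the cascade, so that no strong base meets the isopropenyl group and no acid meets the Si–O bond.
- Assumption: (−)-MIB, (2S)-3-exo-morpholinoisoborneol, is taken to deliver the alkenyl group to the Si face of 6, as it does in dialkylzinc additions; if the sense were opposite, the antipodal ligand would be used.

## Steps

Step 1
Reactants: 1 4-methylpent-3-en-1-ol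
Product: 2 4-methylpent-3-en-1-yl acetate
Conditions: Ac2O, pyridine, DMAP (cat.), CH2Cl2, 0 °C to rt
Reagents that add atoms: acetic anhydride, CC(=O)OC(C)=O
Why: O-acylation of a primary alcohol; the ester is inert to the allylic oxidation and to the thiolation and is removed later by methanolysis.

Step 2
Reactants: 2 4-methylpent-3-en-1-yl acetate
Product: 3 (3E)-5-hydroxy-4-methylpent-3-en-1-yl acetate
Conditions: SeO2 (0.3 equiv), t-BuOOH (2.5 equiv), salicylic acid (cat.), CH2Cl2, rt
Reagents that add atoms: tert-butyl hydroperoxide, CC(C)(C)OO
Why: Catalytic SeO2 allylic hydroxylation (ene reaction, then [2,3]-sigmatropic shift) oxidizes the (E)-methyl group of a trisubstituted alkene. Enal from over-oxidation, a known minor product, is separated; the alkene geometry is erased later in any case.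

Step 3
Reactants: 3 (3E)-5-hydroxy-4-methylpent-3-en-1-yl acetate
Product: 4 (3E)-4-methyl-5-(phenylsulfanyl)pent-3-en-1-yl acetate
Conditions: PhSSPh, n-Bu3P, pyridine, rt
Reagents that add atoms: diphenyl disulfide, c1ccc(SSc2ccccc2)cc1
Why: Disulfide/phosphine redox condensation (Mitsunobu-type): the alkoxyphosphonium ion is displaced by thiolate in an SN2 reaction at the primary allylic carbon, without transposition.

Step 4
Reactants: 4 (3E)-4-methyl-5-(phenylsulfanyl)pent-3-en-1-yl acetate
Product: 5 (3E)-4-methyl-5-(phenylsulfanyl)pent-3-en-1-ol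
Conditions: K2CO3 (0.2 equiv), MeOH, rt
Reagents that add atoms: none
Why: Base-catalysed transesterification of a primary acetate; the allylic sulfide is stable to carbonate in methanol.

Step 5
Reactants: 5 (3E)-4-methyl-5-(phenylsulfanyl)pent-3-en-1-ol
Product: 6 (3E)-4-methyl-5-(phenylsulfanyl)pent-3-enal
Conditions: Dess–Martin periodinane, NaHCO3, CH2Cl2, 0 °C; used at once without chromatography
Reagents that add atoms: none
Why: Dess–Martin oxidation under buffered, base-free conditions; aryl alkyl sulfides react with the periodinane much more slowly than primary alcohols. A beta,gamma-unsaturated aldehyde with a trisubstituted alkene, like its 4-methylpent-3-enal parent, holds its alkene position if used at once.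

Step 6
Reactants: 7 N-methylprop-2-yn-1-amine
Product: 8 tert-butyl N-methyl-N-(prop-2-yn-1-yl)carbamate
Conditions: Boc2O, Et3N, CH2Cl2, 0 °C to rt
Reagents that add atoms: di-tert-butyl dicarbonate, CC(C)(C)OC(=O)OC(=O)OC(C)(C)C
Why: Carbamate formation on a secondary amine; the tertiary carbamate has no N–H and is inert to boranes, organozincs and radicals.

Step 7
Reactants: 8 tert-butyl N-methyl-N-(prop-2-yn-1-yl)carbamate; 6 (3E)-4-methyl-5-(phenylsulfanyl)pent-3-enal
Product: 11 tert-butyl N-[(2E,4R,6E)-4-hydroxy-7-methyl-8-(phenylsulfanyl)octa-2,6-dien-1-yl]-N-methylcarbamate, via alkenylborane 9 (not isolated), via alkenylzinc 10 (not isolated)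
Conditions: Cy2BH, PhMe, 0 °C to rt; Me2Zn, −78 °C; (−)-MIB (5 mol %); then 6, −78 to −10 °C; aq. NH4Cl
Reagents that add atoms: none
Why: Syn hydroboration of the terminal alkyne gives the (E)-alkenylborane, boron-to-zinc exchange gives the alkenylzinc, and the zinc alkoxide of (−)-MIB transfers the alkenyl group to the Si face of 6 (catalytic asymmetric alkenylzinc addition). This sets C6 as (R) (OH > alkenyl > CH2 > H); dialkylzincs do not enolize the aldehyde.

Step 8
Reactants: 11 tert-butyl N-[(2E,4R,6E)-4-hydroxy-7-methyl-8-(phenylsulfanyl)octa-2,6-dien-1-yl]-N-methylcarbamate; 12 (bromomethyl)chlorodimethylsilane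
Product: 13 tert-butyl N-[(2E,4R,6E)-4-{[(bromomethyl)dimethylsilyl]oxy}-7-methyl-8-(phenylsulfanyl)octa-2,6-dien-1-yl]-N-methylcarbamate
Conditions: Et3N, DMAP (cat.), CH2Cl2, 0 °C; filtration through deactivated silica, used at once
Reagents that add atoms: none
Why: O-silylation of a secondary alcohol by a chlorosilane; C6 is not touched. The ether is moisture-sensitive and is not stored.

Step 9
Reactants: 13 tert-butyl N-[(2E,4R,6E)-4-{[(bromomethyl)dimethylsilyl]oxy}-7-methyl-8-(phenylsulfanyl)octa-2,6-dien-1-yl]-N-methylcarbamate
Product: 14 tert-butyl N-methyl-N-{[(1R,5S,6R,7R)-3,3-dimethyl-7-(prop-1-en-2-yl)-2-oxa-3-silabicyclo[3.3.0]octan-6-yl]methyl}carbamate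
Conditions: Bu3SnH (1.3 equiv) and 1,1'-azobis(cyclohexanecarbonitrile) (0.2 equiv) added over 8 h, PhMe (0.01 M), 110 °C; aq. KF
Reagents that add atoms: none
Why: The stannyl radical abstracts bromine from 13; the alpha-silyl radical adds 5-exo-trig to C7 and closes the oxasilolane, the C7a radical adds 5-exo-trig to C4a and closes the cyclopentane, and the tertiary C4 radical loses phenylthiyl by beta-scission, which the stannane turns into thiophenol and a new stannyl radical. The closest known reactions are the 5-exo cyclization of bromomethylsilyl ethers of allylic alcohols and tandem 5-exo cyclizations ended by fragmentation of an allylic sulfide. At C7 the tether forces the new C–C bond syn to the C6 oxygen, but the configuration relative to the C5 chain depends on the rotamer about C6–C7: the product needs the closure in which the chain is axial or inside, so that chain and C7a end up cis on the oxasilolane, whereas the chair with the chain equatorial, normally preferred for a 4-substituted hexenyl radical, gives the trans radical. That trans radical cannot reach C4a without forming a trans-fused bicyclo[3.3.0] system and should be reduced instead, so the second closure acts as a filter and 14 should be the only bicyclic product, at the cost of material diverted to a monocyclic siloxane. At C7a and C4a, C1 takes the exo position of the forming cis-fused bicycle, trans to the ring CH2 on C7, and the attacked alkene lies cis to C1 on the convex face (the usual cis preference of a radical substituted at the radical carbon), which gives C1 cis to the isopropenyl group. The (E)-alkene leaves no allylic strain to forbid the productive rotamer, the methyl groups on silicon keep the cost of an axial chain low, and the high temperature narrows the gap between the two modes. Chemoselectivity (5-exo at C7 before 6-exo at C4a, bromine abstraction before stannyl addition to the allylic sulfide) follows from the rate order of these elementary steps, and dilution with slow addition limits hydrogen transfer from the stannane and from accumulating thiophenol to the first two radicals.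

Step 10
Reactants: 14 tert-butyl N-methyl-N-{[(1R,5S,6R,7R)-3,3-dimethyl-7-(prop-1-en-2-yl)-2-oxa-3-silabicyclo[3.3.0]octan-6-yl]methyl}carbamate
Product: 15 tert-butyl N-{[(1R,2S,3R,5R)-3-hydroxy-2-methyl-5-(prop-1-en-2-yl)cyclopentyl]methyl}-N-methylcarbamate
Conditions: TBAF (5 equiv), wet DMF, 70 °C
Reagents that add atoms: none
Why: Fluoride-induced protodesilylation of a 1-oxa-2-silacyclopentane: the pentacoordinate siliconate undergoes C–Si protonolysis to the C7 methyl and Si–O cleavage to the C6 hydroxyl. No stereocentre is touched; hydrated fluoride is not basic enough to move the isopropenyl double bond, which is why it is used in place of an alkoxide in DMSO.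

Step 11
Reactants: 15 tert-butyl N-{[(1R,2S,3R,5R)-3-hydroxy-2-methyl-5-(prop-1-en-2-yl)cyclopentyl]methyl}-N-methylcarbamate
Product: 16 tert-butyl N-{[(1R,2S,3R,5R)-5-(3-chloroprop-1-en-2-yl)-3-hydroxy-2-methylcyclopentyl]methyl}-N-methylcarbamate
Conditions: Ca(OCl)2, CO2 (solid), CH2Cl2/H2O, 0 °C
Reagents that add atoms: calcium hypochlorite, [Ca+2].[O-]Cl.[O-]Cl
Why: Ene-type chlorination by hypochlorous acid: chlorine adds to the terminal carbon and a methyl proton is lost, giving the 2-(chloromethyl)allyl unit. Isopropenyl terpenoids with a free secondary hydroxyl react this way, and the tertiary carbamate has no N–H to chlorinate.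

Step 12
Reactants: 16 tert-butyl N-{[(1R,2S,3R,5R)-5-(3-chloroprop-1-en-2-yl)-3-hydroxy-2-methylcyclopentyl]methyl}-N-methylcarbamate
Product: 18 (4aR,6R,7S,7aR)-2,7-dimethyl-4-methylideneoctahydro-1H-cyclopenta[c]pyridin-6-ol, via amine salt 17 (not isolated)
Conditions: TFA, CH2Cl2, 0 °C; concentrate; K2CO3, NaI (cat.), MeCN (0.02 M), 50 °C
Reagents that add atoms: none
Why: Acidolysis of the Boc group, then intramolecular 6-exo-tet SN2 N-alkylation by the allylic chloride (iodide catalysis); dilution suppresses intermolecular alkylation and the hydroxyl does not compete with the amine. C1 and C4 are cis on the cyclopentane, so the ring closes without strain.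

Step 13
Reactants: 18 (4aR,6R,7S,7aR)-2,7-dimethyl-4-methylideneoctahydro-1H-cyclopenta[c]pyridin-6-ol
Product: 19 (4R,4aS,6R,7S,7aR)-2,4,7-trimethyloctahydro-1H-cyclopenta[c]pyridin-6-ol
Conditions: H2 (1 atm), PtO2 (cat.), EtOH, rt
Reagents that add atoms: none
Why: Heterogeneous hydrogenation of the exocyclic alkene: hydrogen should add to C4 from the face anti to the C4a–C5 bond, the convex face of the cis-fused bicycle and the usual course for a methylidene next to a ring-fusion carbon. This places the C4 methyl cis to C5 (4R); PtO2 is chosen over palladium to limit alkene migration.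

Step 14
Reactants: 20 (2E)-3-(4-hydroxyphenyl)prop-2-enoic acid (two molecules)
Product: 21 (1α,2α,3β,4β)-2,4-bis(4-hydroxyphenyl)cyclobutane-1,3-dicarboxylic acid
Conditions: hν (medium-pressure Hg lamp, Pyrex), crystalline powder suspended in hexane, rt
Reagents that add atoms: (2E)-3-(4-hydroxyphenyl)prop-2-enoic acid (the second molecule of 20), OC(=O)/C=C/c1ccc(O)cc1
Why: Topochemical head-to-tail [2+2] photocycloaddition in the crystal, in which two molecules of 20 related by a centre of symmetry (alpha-type packing) join through their alkene carbons. All four cyclobutane centres are fixed by the packing and the product is achiral.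

Step 15
Reactants: 21 (1α,2α,3β,4β)-2,4-bis(4-hydroxyphenyl)cyclobutane-1,3-dicarboxylic acid
Product: 23 (1α,2α,3β,4β)-2,4-bis{4-[(tert-butyldimethylsilyl)oxy]phenyl}cyclobutane-1,3-dicarboxylic acid, via tetrasilyl derivative 22 (not isolated)
Conditions: TBSCl (4.6 equiv), imidazole, DMF, rt; then AcOH/THF/H2O, rt
Reagents that add atoms: tert-butyldimethylsilyl chloride (two molecules, one per phenol), CC(C)(C)[Si](C)(C)Cl.CC(C)(C)[Si](C)(C)Cl
Why: Silylation of phenols and acids, then selective hydrolysis of the labile silyl esters under mild acid, to which aryl silyl ethers are stable. A silyl ether, unlike an aryl acetate, cannot transfer an acyl group to 19 in the next step.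

Step 16
Reactants: 23 (1α,2α,3β,4β)-2,4-bis{4-[(tert-butyldimethylsilyl)oxy]phenyl}cyclobutane-1,3-dicarboxylic acid; 19 (4R,4aS,6R,7S,7aR)-2,4,7-trimethyloctahydro-1H-cyclopenta[c]pyridin-6-ol (two molecules)
Product: 25 bis[(4R,4aS,6R,7S,7aR)-2,4,7-trimethyloctahydro-1H-cyclopenta[c]pyridin-6-yl] (1α,2α,3β,4β)-2,4-bis{4-[(tert-butyldimethylsilyl)oxy]phenyl}cyclobutane-1,3-dicarboxylate, via diacid dichloride 24 (not isolated)
Conditions: (COCl)2, DMF (cat.), CH2Cl2, 0 °C to rt; concentrate; 19 (2.2 equiv), pyridine, DMAP (0.2 equiv), CH2Cl2, 0 °C to rt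
Reagents that add atoms: (4R,4aS,6R,7S,7aR)-2,4,7-trimethyloctahydro-1H-cyclopenta[c]pyridin-6-ol (the second molecule of 19), C[C@H]1[C@@H]2CN(C)C[C@H](C)[C@@H]2C[C@H]1O
Why: Acid chloride formation, then DMAP-catalysed acylation of the secondary alcohol at both acyl groups; the C6–O bond is not broken, so C6 keeps its configuration. Pyridine rather than a trialkylamine is used to avoid ketene formation and epimerization of the cyclobutane; two identical alcohols and a centrosymmetric diacid can give only one diester.

Step 17
Reactants: 25 bis[(4R,4aS,6R,7S,7aR)-2,4,7-trimethyloctahydro-1H-cyclopenta[c]pyridin-6-yl] (1α,2α,3β,4β)-2,4-bis{4-[(tert-butyldimethylsilyl)oxy]phenyl}cyclobutane-1,3-dicarboxylate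
Product: 26 bis[(4R,4aS,6R,7S,7aR)-2,4,7-trimethyloctahydro-1H-cyclopenta[c]pyridin-6-yl] (1α,2α,3β,4β)-2,4-bis(4-hydroxyphenyl)cyclobutane-1,3-dicarboxylate (CNP0180864.2)
Conditions: TBAF, AcOH (1:1), THF, 0 °C
Reagents that add atoms: none
Why: Fluoride cleavage of the aryl silyl ethers, buffered with acetic acid so that neither the esters nor the centres alpha to them meet base.

## Compound list

1 | 4-methylpent-3-en-1-ol | CC(C)=CCCO | starting material
2 | 4-methylpent-3-en-1-yl acetate | CC(C)=CCCOC(C)=O | intermediate
3 | (3E)-5-hydroxy-4-methylpent-3-en-1-yl acetate | OC/C(C)=C/CCOC(C)=O | intermediate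
4 | (3E)-4-methyl-5-(phenylsulfanyl)pent-3-en-1-yl acetate | CC(=O)OCC/C=C(\C)CSc1ccccc1 | intermediate
5 | (3E)-4-methyl-5-(phenylsulfanyl)pent-3-en-1-ol | OCC/C=C(\C)CSc1ccccc1 | intermediate
6 | (3E)-4-methyl-5-(phenylsulfanyl)pent-3-enal | O=CC/C=C(\C)CSc1ccccc1 | intermediate
7 | N-methylprop-2-yn-1-amine | CNCC#C | starting material
8 | tert-butyl N-methyl-N-(prop-2-yn-1-yl)carbamate | CN(CC#C)C(=O)OC(C)(C)C | intermediate
9 | tert-butyl N-[(2E)-3-(dicyclohexylboranyl)prop-2-en-1-yl]-N-methylcarbamate | CN(C/C=C/B(C1CCCCC1)C1CCCCC1)C(=O)OC(C)(C)C | intermediate (not isolated)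
10 | {(1E)-3-[(tert-butoxycarbonyl)(methyl)amino]prop-1-en-1-yl}(methyl)zinc | CN(C/C=C/[Zn]C)C(=O)OC(C)(C)C | intermediate (not isolated)
11 | tert-butyl N-[(2E,4R,6E)-4-hydroxy-7-methyl-8-(phenylsulfanyl)octa-2,6-dien-1-yl]-N-methylcarbamate | O[C@H](C/C=C(\C)CSc1ccccc1)/C=C/CN(C)C(=O)OC(C)(C)C | intermediate
12 | (bromomethyl)chlorodimethylsilane | C[Si](C)(Cl)CBr | starting material
13 | tert-butyl N-[(2E,4R,6E)-4-{[(bromomethyl)dimethylsilyl]oxy}-7-methyl-8-(phenylsulfanyl)octa-2,6-dien-1-yl]-N-methylcarbamate | BrC[Si](C)(C)O[C@H](C/C=C(\C)CSc1ccccc1)/C=C/CN(C)C(=O)OC(C)(C)C | intermediate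
14 | tert-butyl N-methyl-N-{[(1R,5S,6R,7R)-3,3-dimethyl-7-(prop-1-en-2-yl)-2-oxa-3-silabicyclo[3.3.0]octan-6-yl]methyl}carbamate | C[Si]1(C)C[C@H]2[C@H](CN(C)C(=O)OC(C)(C)C)[C@H](C(C)=C)C[C@H]2O1 | intermediate
15 | tert-butyl N-{[(1R,2S,3R,5R)-3-hydroxy-2-methyl-5-(prop-1-en-2-yl)cyclopentyl]methyl}-N-methylcarbamate | C[C@H]1[C@H](CN(C)C(=O)OC(C)(C)C)[C@H](C(C)=C)C[C@H]1O | intermediate
16 | tert-butyl N-{[(1R,2S,3R,5R)-5-(3-chloroprop-1-en-2-yl)-3-hydroxy-2-methylcyclopentyl]methyl}-N-methylcarbamate | C[C@H]1[C@H](CN(C)C(=O)OC(C)(C)C)[C@H](C(=C)CCl)C[C@H]1O | intermediate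
17 | (1R,2S,3R,4R)-4-(3-chloroprop-1-en-2-yl)-2-methyl-3-[(methylamino)methyl]cyclopentan-1-ol (present as its trifluoroacetate salt) | C[C@H]1[C@H](CNC)[C@H](C(=C)CCl)C[C@H]1O | intermediate (not isolated)
18 | (4aR,6R,7S,7aR)-2,7-dimethyl-4-methylideneoctahydro-1H-cyclopenta[c]pyridin-6-ol | C[C@H]1[C@@H]2CN(C)CC(=C)[C@@H]2C[C@H]1O | intermediate
19 | (4R,4aS,6R,7S,7aR)-2,4,7-trimethyloctahydro-1H-cyclopenta[c]pyridin-6-ol | C[C@H]1[C@@H]2CN(C)C[C@H](C)[C@@H]2C[C@H]1O | intermediate
20 | (2E)-3-(4-hydroxyphenyl)prop-2-enoic acid | OC(=O)/C=C/c1ccc(O)cc1 | starting material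
21 | (1α,2α,3β,4β)-2,4-bis(4-hydroxyphenyl)cyclobutane-1,3-dicarboxylic acid | OC(=O)[C@H]1[C@H](c2ccc(O)cc2)[C@H](C(=O)O)[C@H]1c1ccc(O)cc1 | intermediate
22 | bis(tert-butyldimethylsilyl) (1α,2α,3β,4β)-2,4-bis{4-[(tert-butyldimethylsilyl)oxy]phenyl}cyclobutane-1,3-dicarboxylate | CC(C)(C)[Si](C)(C)OC(=O)[C@H]1[C@H](c2ccc(O[Si](C)(C)C(C)(C)C)cc2)[C@H](C(=O)O[Si](C)(C)C(C)(C)C)[C@H]1c1ccc(O[Si](C)(C)C(C)(C)C)cc1 | intermediate (not isolated)
23 | (1α,2α,3β,4β)-2,4-bis{4-[(tert-butyldimethylsilyl)oxy]phenyl}cyclobutane-1,3-dicarboxylic acid | OC(=O)[C@H]1[C@H](c2ccc(O[Si](C)(C)C(C)(C)C)cc2)[C@H](C(=O)O)[C@H]1c1ccc(O[Si](C)(C)C(C)(C)C)cc1 | intermediate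
24 | (1α,2α,3β,4β)-2,4-bis{4-[(tert-butyldimethylsilyl)oxy]phenyl}cyclobutane-1,3-dicarbonyl dichloride | ClC(=O)[C@H]1[C@H](c2ccc(O[Si](C)(C)C(C)(C)C)cc2)[C@H](C(Cl)=O)[C@H]1c1ccc(O[Si](C)(C)C(C)(C)C)cc1 | intermediate (not isolated)
25 | bis[(4R,4aS,6R,7S,7aR)-2,4,7-trimethyloctahydro-1H-cyclopenta[c]pyridin-6-yl] (1α,2α,3β,4β)-2,4-bis{4-[(tert-butyldimethylsilyl)oxy]phenyl}cyclobutane-1,3-dicarboxylate | C[C@H]1[C@@H]2CN(C)C[C@H](C)[C@@H]2C[C@H]1OC(=O)[C@H]1[C@H](c2ccc(O[Si](C)(C)C(C)(C)C)cc2)[C@H](C(=O)O[C@@H]2C[C@@H]3[C@@H](CN(C)C[C@@H]3C)[C@@H]2C)[C@H]1c1ccc(O[Si](C)(C)C(C)(C)C)cc1 | intermediate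
26 | bis[(4R,4aS,6R,7S,7aR)-2,4,7-trimethyloctahydro-1H-cyclopenta[c]pyridin-6-yl] (1α,2α,3β,4β)-2,4-bis(4-hydroxyphenyl)cyclobutane-1,3-dicarboxylate | C[C@H]1[C@@H]2CN(C)C[C@H](C)[C@@H]2C[C@H]1OC(=O)[C@H]1[C@H](c2ccc(O)cc2)[C@H](C(=O)O[C@@H]2C[C@@H]3[C@@H](CN(C)C[C@@H]3C)[C@@H]2C)[C@H]1c1ccc(O)cc1 | target

## Step count and least certain steps

Total: 17 steps. Longest linear sequence: 14 steps (1 to 5, 7 to 13, 16, 17).

Step 9 (key step). The most likely failure is poor facial selectivity in the first closure: attack on C7 through the rotamer with the C5 chain equatorial or outside, the mode the chair model usually favours, followed by reduction of a C7a radical that cannot reach C4a. This costs material, not stereochemical purity. Further losses may come from hydrogen transfer from thiophenol or the stannane to the alpha-silyl or C7a radical before ring closure, from 6-exo closure of the alpha-silyl radical onto C4a, and from stannyl attack on the allylic sulfide.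

The fallback sets out from 6 and returns at 15. It makes the C6–C7 pair before any radical step and closes the cyclopentane in the C6-epimeric series, where all substituent effects of an open-chain 5-exo closure point the same way.
- An Evans syn-aldol of 6 with (4R)-4-benzyl-3-propanoyl-1,3-oxazolidin-2-one (Bu2BOTf, i-Pr2NEt, non-oxidative work-up) would give imide F1.
- TBSOTf and 2,6-lutidine give silyl ether F2, LiBH4 removes the auxiliary to give alcohol F3, and Dess–Martin oxidation gives aldehyde F4.
- LiCH2N(Me)Boc (from tert-butyl dimethylcarbamate, s-BuLi, TMEDA) adds to give carbinol F5 as a mixture at the new centre, which does not matter; PhOC(S)Cl, pyridine and DMAP give thionocarbonate F6.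
- Bu3SnH with a radical initiator generates the C7a radical (Barton–McCombie-type), which closes 5-exo onto C4a with loss of phenylthiyl to give cyclopentane F7. The C7 methyl (trans to the new bond), the C6 silyloxy group (cis) and the C1 substituent (cis) all favour the same chair, which carries the natural configuration at C7, C7a and C4a.
- TBAF gives the C6-epimeric alcohol F8, Dess–Martin oxidation gives ketone F9, and LiBH(s-Bu)3, attacking anti to the C7 methyl, returns the cis alcohol 15.

Step 7. Enantioselectivity may be eroded with an alpha-unbranched aldehyde and a coordinating carbamate (uncatalysed alkenyl or methyl transfer), and the double bond of 6 may move into conjugation before addition. The fallback sets out from 6 and 8 and returns at 11: deprotonation of 8 (n-BuLi, THF, −78 °C) and addition to 6 gives racemic propargylic alcohol F10; MnO2 gives ynone F11; Noyori transfer hydrogenation with RuCl[(R,R)-TsDPEN](p-cymene) in i-PrOH without added base gives (R)-propargylic alcohol F12; trans-selective reduction with NaAlH2(OCH2CH2OMe)2 at 0 °C gives 11.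

Step 13. Facial discrimination may be insufficient, because two chair forms of the cis-fused bicycle are accessible and the hydroxyl and amine can anchor the substrate to the catalyst surface; the alkene may also migrate into the ring. The fallback sets out from 15 and returns at 19, setting C4 on the open chain by catalyst control. SeO2/t-BuOOH oxidizes the isopropenyl methyl group to give allylic alcohol F13. Hydrogenation with [Ir(cod)(t-Bu-PHOX)][B(3,5-(CF3)2C6H3)4], using the ligand enantiomer that delivers (R) at C4, gives diol F14. TsCl/pyridine at 0 °C sulfonylates the primary hydroxyl selectively to give tosylate F15. TFA, then K2CO3 in MeCN, removes the Boc group and closes the piperidine by N-alkylation to give 19.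

Step 16. The second acylation at the hindered carbinol may stall, leaving mono-ester, and the acid chloride may epimerize through a ketene. The fallback sets out from 19 and returns at 25, making the esters by SN2 inversion instead. A Mitsunobu reaction of 19 with 4-nitrobenzoic acid (PPh3, DIAD) gives the inverted ester F16; K2CO3/MeOH gives the C6-epimeric alcohol F17; a double Mitsunobu reaction of F17 with diacid 23 (n-Bu3P, N,N,N',N'-tetramethylazodicarboxamide) inverts C6 again and gives 25.

## Further compounds

F1 | step 9 | (4R)-4-benzyl-3-[(2R,3S,5E)-3-hydroxy-2,6-dimethyl-7-(phenylsulfanyl)hept-5-enoyl]-1,3-oxazolidin-2-one | O=C1OC[C@@H](Cc2ccccc2)N1C(=O)[C@H](C)[C@@H](O)C/C=C(\C)CSc1ccccc1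
F2 | step 9 | (4R)-4-benzyl-3-[(2R,3S,5E)-3-{[tert-butyl(dimethyl)silyl]oxy}-2,6-dimethyl-7-(phenylsulfanyl)hept-5-enoyl]-1,3-oxazolidin-2-one | O=C1OC[C@@H](Cc2ccccc2)N1C(=O)[C@H](C)[C@@H](O[Si](C)(C)C(C)(C)C)C/C=C(\C)CSc1ccccc1
F3 | step 9 | (2S,3S,5E)-3-{[tert-butyl(dimethyl)silyl]oxy}-2,6-dimethyl-7-(phenylsulfanyl)hept-5-en-1-ol | OC[C@H](C)[C@@H](O[Si](C)(C)C(C)(C)C)C/C=C(\C)CSc1ccccc1
F4 | step 9 | (2R,3S,5E)-3-{[tert-butyl(dimethyl)silyl]oxy}-2,6-dimethyl-7-(phenylsulfanyl)hept-5-enal | O=C[C@H](C)[C@@H](O[Si](C)(C)C(C)(C)C)C/C=C(\C)CSc1ccccc1
F5 | step 9 | tert-butyl N-[(3S,4S,6E)-4-{[tert-butyl(dimethyl)silyl]oxy}-2-hydroxy-3,7-dimethyl-8-(phenylsulfanyl)oct-6-en-1-yl]-N-methylcarbamate (both C2 epimers) | CN(CC(O)[C@H](C)[C@@H](O[Si](C)(C)C(C)(C)C)C/C=C(\C)CSc1ccccc1)C(=O)OC(C)(C)C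
F6 | step 9 | tert-butyl N-[(3S,4S,6E)-4-{[tert-butyl(dimethyl)silyl]oxy}-3,7-dimethyl-2-[(phenoxycarbonothioyl)oxy]-8-(phenylsulfanyl)oct-6-en-1-yl]-N-methylcarbamate (both C2 epimers) | CN(CC(OC(=S)Oc1ccccc1)[C@H](C)[C@@H](O[Si](C)(C)C(C)(C)C)C/C=C(\C)CSc1ccccc1)C(=O)OC(C)(C)C
F7 | step 9 | tert-butyl N-{[(1R,2S,3S,5R)-3-{[tert-butyl(dimethyl)silyl]oxy}-2-methyl-5-(prop-1-en-2-yl)cyclopentyl]methyl}-N-methylcarbamate | C[C@H]1[C@H](CN(C)C(=O)OC(C)(C)C)[C@H](C(C)=C)C[C@@H]1O[Si](C)(C)C(C)(C)C
F8 | step 9 | tert-butyl N-{[(1R,2S,3S,5R)-3-hydroxy-2-methyl-5-(prop-1-en-2-yl)cyclopentyl]methyl}-N-methylcarbamate | C[C@H]1[C@H](CN(C)C(=O)OC(C)(C)C)[C@H](C(C)=C)C[C@@H]1O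
F9 | step 9 | tert-butyl N-methyl-N-{[(1R,2S,5R)-2-methyl-3-oxo-5-(prop-1-en-2-yl)cyclopentyl]methyl}carbamate | C[C@H]1[C@H](CN(C)C(=O)OC(C)(C)C)[C@H](C(C)=C)CC1=O
F10 | step 7 | tert-butyl N-[(6E)-4-hydroxy-7-methyl-8-(phenylsulfanyl)oct-6-en-2-yn-1-yl]-N-methylcarbamate (racemic) | CN(CC#CC(O)C/C=C(\C)CSc1ccccc1)C(=O)OC(C)(C)C
F11 | step 7 | tert-butyl N-methyl-N-[(6E)-7-methyl-4-oxo-8-(phenylsulfanyl)oct-6-en-2-yn-1-yl]carbamate | CN(CC#CC(=O)C/C=C(\C)CSc1ccccc1)C(=O)OC(C)(C)C
F12 | step 7 | tert-butyl N-[(4R,6E)-4-hydroxy-7-methyl-8-(phenylsulfanyl)oct-6-en-2-yn-1-yl]-N-methylcarbamate | CN(CC#C[C@H](O)C/C=C(\C)CSc1ccccc1)C(=O)OC(C)(C)C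
F13 | step 13 | tert-butyl N-{[(1R,2S,3R,5R)-3-hydroxy-5-(3-hydroxyprop-1-en-2-yl)-2-methylcyclopentyl]methyl}-N-methylcarbamate | C[C@H]1[C@H](CN(C)C(=O)OC(C)(C)C)[C@H](C(=C)CO)C[C@H]1O
F14 | step 13 | tert-butyl N-{[(1R,2S,3R,5R)-3-hydroxy-5-[(2R)-1-hydroxypropan-2-yl]-2-methylcyclopentyl]methyl}-N-methylcarbamate | C[C@H]1[C@H](CN(C)C(=O)OC(C)(C)C)[C@H]([C@@H](C)CO)C[C@H]1O
F15 | step 13 | (2R)-2-[(1R,2R,3S,4R)-2-{[(tert-butoxycarbonyl)(methyl)amino]methyl}-4-hydroxy-3-methylcyclopentyl]propyl 4-methylbenzenesulfonate | C[C@H]1[C@H](CN(C)C(=O)OC(C)(C)C)[C@H]([C@@H](C)COS(=O)(=O)c2ccc(C)cc2)C[C@H]1O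
F16 | step 16 | (4R,4aS,6S,7S,7aR)-2,4,7-trimethyloctahydro-1H-cyclopenta[c]pyridin-6-yl 4-nitrobenzoate | C[C@H]1[C@@H]2CN(C)C[C@H](C)[C@@H]2C[C@@H]1OC(=O)c1ccc([N+](=O)[O-])cc1
F17 | step 16 | (4R,4aS,6S,7S,7aR)-2,4,7-trimethyloctahydro-1H-cyclopenta[c]pyridin-6-ol | C[C@H]1[C@@H]2CN(C)C[C@H](C)[C@@H]2C[C@@H]1O
A1 | alternative 1 | N-methylglycine (sarcosine) | CNCC(=O)O
A2 | alternative 1 | N-methyl-N-{[(1R)-3-oxocyclopentyl]acetyl}glycine | OC(=O)CN(C)C(=O)C[C@@H]1CCC(=O)C1
A3 | alternative 1 | (4aS,7aS)-2-methylhexahydro-1H-cyclopenta[c]pyridine-3,7(2H,4H)-dione | CN1C[C@H]2C(=O)CC[C@H]2CC1=O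
A4 | alternative 2 | (3S,4R)-4-{[tert-butyl(dimethyl)silyl]oxy}-3-methylocta-1,6-diyne | C#C[C@H](C)[C@H](O[Si](C)(C)C(C)(C)C)CC#CC
A5 | alternative 2 | methyl isocyanate | CN=C=O
A6 | alternative 2 | (6R,7S)-6-{[tert-butyl(dimethyl)silyl]oxy}-2,4,7-trimethyl-2,5,6,7-tetrahydro-3H-cyclopenta[c]pyridin-3-one | C[C@@H]1[C@H](O[Si](C)(C)C(C)(C)C)CC2=C(C)C(=O)N(C)C=C12
A7 | alternative 3 | ethyl (2E)-2-methyl-5-nitropent-2-enoate | CCOC(=O)/C(C)=C/CC[N+](=O)[O-]
A8 | alternative 3 | (2E)-but-2-enal | C/C=C/C=O
A9 | alternative 3 | ethyl 2-[(1R,2S,3R)-2-formyl-3-methyl-4-nitrocyclopentyl]propanoate (epimers at the nitro carbon and at the propanoate alpha-carbon) | O=C[C@@H]1[C@@H](C)C([N+](=O)[O-])C[C@H]1C(C)C(=O)OCC
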